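**Plan** (germacrane numbering throughout: C1 ketone, C2=C3 furanone alkene, C4=C5 with C15 on C4, C6 lactone carbinol, C7, C8 ester carbinol, C9, C10 quaternary ether carbon with C14, C11=C13, C12)
- Feature used: the C2=C3–C4=C5 diene is trans within the ten-membered ring at C2=C3 (part of the furanone ring C1–C2–C3–O–C10) and cis at C4=C5. This is the diene a cis-fused cyclobutene C2–C3=C4–C5 releases when its C2–C5 bond opens by conrotation.
- Retrosynthesis: the C15 O–Si bond is cut first. C2–C3 and C4–C5 are then cut (C2–C5 restored) to give cyclooct-2-enone 30 with an alkynyl ether on the C10 oxygen. 30 is cut at C2=C5 (metathesis), at the lactone O–C12 bond and at C7–C8 (allylindium addition), giving aldehyde 15 and allylic bromide 22.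
- Forward: citramalic acid → hydroxy lactone → dichlorovinyl ether → alkynyl ether aldehyde 15, which is joined to 22 at C7–C8. The rings then arise in the order lactone (step 16), eight-membered ring (step 18), furanone and ten-membered carbocycle together (step 19).
- Stereochemistry: C10 comes from (S)-citramalic acid and C6 from (R)-but-3-ene-1,2-diol. C7 and C8 come from the chair allylindium addition under control of C6. The cis C2=C5 alkene follows from the eight-membered ring, and the cis C4=C5 alkene from the forced sense of conrotation.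

Key step: step 19

Remark on the chemistry: C1 of compounds 9–15 and 24–28 and the carbinol carbon of 21 are epimer mixtures carried as such, because steps 17 and 13 turn these centres into sp2 carbons.

**Step 1**
Reactants: 1 (S)-citramalic acid
Product: 2 2-[(4S)-2,2,4-trimethyl-5-oxo-1,3-dioxolan-4-yl]acetic acid
Conditions: Me2C(OMe)2, PPTS (cat.), acetone, rt
Reagents that add atoms: 2,2-dimethoxypropane, COC(C)(C)OC
Why: Acid-catalysed transacetalisation should close the five-membered dioxolanone on the α-hydroxy acid unit rather than the six-membered alternative, masking C1 and the tertiary hydroxyl and leaving the C8 carboxyl free, with C10 untouched.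

**Step 2**
Reactants: 2 2-[(4S)-2,2,4-trimethyl-5-oxo-1,3-dioxolan-4-yl]acetic acid
Product: 4 (3S)-3-hydroxy-3-methyloxolan-2-one, via dioxolanone alcohol 3 (not isolated)
Conditions: BH3·SMe2, THF, 0 °C → rt; MeOH; then TsOH·H2O (cat.), CH2Cl2, rt
Reagents that add atoms: none
Why: Borane reduces the free carboxylic acid chemoselectively beside the dioxolanone, and acid-catalysed translactonisation of the new primary alcohol onto the activated acyl group should expel acetone and give the γ-lactone with the tertiary hydroxyl free.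

**Step 3**
Reactants: 4 (3S)-3-hydroxy-3-methyloxolan-2-one; 5 trichloroethylene
Product: 6 (3S)-3-[(E)-1,2-dichloroethenyloxy]-3-methyloxolan-2-one
Conditions: KH, THF, 0 °C; then Cl2C=CHCl, −50 °C → rt
Reagents that add atoms: none
Why: Addition of a potassium alkoxide to dichloroacetylene formed in situ from trichloroethylene (the standard dichlorovinyl ether synthesis) should give the E ether; it is done at the lactone stage, where there is no α-hydrogen and no neighbouring silyl ether that could migrate to the alkoxide.

**Step 4**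
Reactants: 6 (3S)-3-[(E)-1,2-dichloroethenyloxy]-3-methyloxolan-2-one
Product: 7 (3S)-3-[(E)-1,2-dichloroethenyloxy]-3-methyloxolan-2-ol (anomer mixture)
Conditions: i-Bu2AlH, CH2Cl2, −78 °C
Reagents that add atoms: none
Why: Half-reduction of a γ-lactone to the lactol stops at the aluminium hemiacetal at low temperature, and the dichlorovinyl ether is inert to the hydride.

**Step 5**
Reactants: 7 (3S)-3-[(E)-1,2-dichloroethenyloxy]-3-methyloxolan-2-ol; 8 vinylmagnesium bromide
Product: 9 (3S)-3-[(E)-1,2-dichloroethenyloxy]-3-methylhex-5-ene-1,4-diol (C4 epimers; C4 of this name is C1 of the target)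
Conditions: CH2=CHMgBr (3 equiv), THF, 0 °C → rt
Reagents that add atoms: none
Why: Grignard addition to the open-chain hydroxy aldehyde in equilibrium with the lactol forms the C1–C2 bond; the new C1 carbinol is not controlled and need not be, since it becomes the ketone in step 17.

**Step 6**
Reactants: 9 (3S)-3-[(E)-1,2-dichloroethenyloxy]-3-methylhex-5-ene-1,4-diol
Product: 10 (3S)-3-[(E)-1,2-dichloroethenyloxy]-3-methyl-1,4-bis(triethylsilyloxy)hex-5-ene (C4 epimers)
Conditions: Et3SiCl, imidazole, DMAP (cat.), CH2Cl2, 0 °C → rt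
Reagents that add atoms: chlorotriethylsilane, CC[Si](Cl)(CC)CC
Why: Standard silylation protects the primary (C8) and secondary (C1) hydroxyls as ethers that survive butyllithium and can later be removed by fluoride without acid.

**Step 7**
Reactants: 10 (3S)-3-[(E)-1,2-dichloroethenyloxy]-3-methyl-1,4-bis(triethylsilyloxy)hex-5-ene
Product: 13 (3S)-3-methyl-1,4-bis(triethylsilyloxy)-3-[3-(triisopropylsilyloxy)prop-1-ynyloxy]hex-5-ene (C4 epimers), via lithium alkynyl ether 11 (not isolated), via lithium alkoxide 12 (not isolated)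
Conditions: n-BuLi (2.3 equiv), THF, −78 → −40 °C; (CH2O)n, → 0 °C; i-Pr3SiCl, DMPU, 0 °C → rt
Reagents that add atoms: formaldehyde (from paraformaldehyde), C=O; chlorotriisopropylsilane, CC(C)[Si](Cl)(C(C)C)C(C)C
Why: In the dichlorovinyl ether route to alkynyl ethers, deprotonation and loss of LiCl give the chloroalkynyl ether and chlorine–lithium exchange gives the lithium alkynyl ether, which formaldehyde hydroxymethylates at C15; silylating the alkoxide in the flask avoids handling the rearrangement-prone 3-alkoxypropargyl alcohol.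

**Step 8**
Reactants: 13 (3S)-3-methyl-1,4-bis(triethylsilyloxy)-3-[3-(triisopropylsilyloxy)prop-1-ynyloxy]hex-5-ene
Product: 14 (3S)-3-methyl-4-(triethylsilyloxy)-3-[3-(triisopropylsilyloxy)prop-1-ynyloxy]hex-5-en-1-ol (C4 epimers)
Conditions: Bu4NF/AcOH (1:1, 1 equiv), THF, −20 → 0 °C
Reagents that add atoms: none
Why: Buffered fluoride should cleave the unhindered primary triethylsilyl ether well before the secondary one next to the quaternary carbon and the primary triisopropylsilyl ether, and the buffer keeps the medium non-basic for the alkynyl ether.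

**Step 9**
Reactants: 14 (3S)-3-methyl-4-(triethylsilyloxy)-3-[3-(triisopropylsilyloxy)prop-1-ynyloxy]hex-5-en-1-ol
Product: 15 (3S)-3-methyl-4-(triethylsilyloxy)-3-[3-(triisopropylsilyloxy)prop-1-ynyloxy]hex-5-enal (C4 epimers)
Conditions: Dess–Martin periodinane, pyridine, CH2Cl2, 0 °C
Reagents that add atoms: none
Why: Dess–Martin oxidation buffered with pyridine is neutral enough for the acid-labile alkynyl ether; the β-alkynyloxy aldehyde is used crude at once because base would expel the ynolate by E1cB elimination.

**Step 10**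
Reactants: 16 (R)-but-3-ene-1,2-diol
Product: 17 (R)-1,2-bis(triethylsilyloxy)but-3-ene
Conditions: Et3SiCl, imidazole, CH2Cl2, 0 °C → rt
Reagents that add atoms: chlorotriethylsilane, CC[Si](Cl)(CC)CC
Why: Routine bis-silylation of a 1,2-diol; the stereocentre (later C6) is not involved.

**Step 11**
Reactants: 17 (R)-1,2-bis(triethylsilyloxy)but-3-ene
Product: 18 (R)-2-(triethylsilyloxy)but-3-enal
Conditions: (COCl)2, DMSO, CH2Cl2, −78 → −40 °C; Et3N, −78 → 0 °C
Reagents that add atoms: none
Why: Under Swern conditions a primary triethylsilyl ether is converted directly into the aldehyde while a secondary one survives (known oxidative desilylation), and low temperature with immediate use protects the α-stereocentre.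

**Step 12**
Reactants: 18 (R)-2-(triethylsilyloxy)but-3-enal; 19 methyl propiolate
Product: 21 methyl (4R)-3-hydroxy-2-methylidene-4-(triethylsilyloxy)hex-5-enoate (C3 epimers), via vinylalane 20 (not isolated)
Conditions: i-Bu2AlH, NMO, THF, 0 °C; methyl propiolate; then 18, 0 °C → rt
Reagents that add atoms: none
Why: Hydroalumination of the propiolate gives the α-alumino acrylate, which adds to the aldehyde to give a Morita–Baylis–Hillman-type adduct without amine base, so the epimerisable aldehyde is spared; the new carbinol is an epimer mixture that becomes sp2 in step 13.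

**Step 13**
Reactants: 21 methyl (4R)-3-hydroxy-2-methylidene-4-(triethylsilyloxy)hex-5-enoate
Product: 22 methyl (2Z,4R)-2-(bromomethyl)-4-(triethylsilyloxy)hexa-2,5-dienoate
Conditions: NBS, Me2S, CH2Cl2, −20 → 0 °C
Reagents that add atoms: N-bromosuccinimide, O=C1CCC(=O)N1Br
Why: Corey–Kim-type activation of the allylic alcohol and SN2' attack of bromide should give the thermodynamically preferred Z bromide (C6 cis to CH2Br), as is usual for such adducts, without touching C6.

**Step 14**
Reactants: 15 (3S)-3-methyl-4-(triethylsilyloxy)-3-[3-(triisopropylsilyloxy)prop-1-ynyloxy]hex-5-enal; 22 methyl (2Z,4R)-2-(bromomethyl)-4-(triethylsilyloxy)hexa-2,5-dienoate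
Product: 24 methyl (3R,4R,6S)-4-hydroxy-6-methyl-2-methylidene-7-(triethylsilyloxy)-3-[(1R)-1-(triethylsilyloxy)prop-2-enyl]-6-[3-(triisopropylsilyloxy)prop-1-ynyloxy]non-8-enoate (C7 epimers; C7 of this name is C1 of the target), via allylindium reagent 23 (not isolated)
Conditions: In powder, THF/DMF, rt
Reagents that add atoms: none
Why: In this indium-mediated Barbier allylation the Z allylindium should react through a chair six-membered transition state with C6 axial, giving the 7,8-syn relationship, and the aldehyde should approach the allyl face anti to the silyloxy group in the conformer with C6–H eclipsing the double bond (allylic 1,3-strain), setting C7 and thereby C8 relative to C6 as the trans lactone requires.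

**Step 15**
Reactants: 24 the hydroxy ester of step 14; 25 isovaleric anhydride
Product: 26 methyl (3R,4R,6S)-6-methyl-4-(3-methylbutanoyloxy)-2-methylidene-7-(triethylsilyloxy)-3-[(1R)-1-(triethylsilyloxy)prop-2-enyl]-6-[3-(triisopropylsilyloxy)prop-1-ynyloxy]non-8-enoate (C7 epimers)
Conditions: (i-BuCO)2O, Et3N, DMAP (cat.), CH2Cl2, 0 °C → rt
Reagents that add atoms: none
Why: DMAP-catalysed acylation of the only free hydroxyl installs the C8 isovalerate with retention and blocks C8–OH from competing for the lactone.

**Step 16**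
Reactants: 26 the isovalerate of step 15
Product: 28 (1R,3S)-1-[(2R,3R)-2-ethenyl-4-methylidene-5-oxooxolan-3-yl]-4-hydroxy-3-methyl-3-[3-(triisopropylsilyloxy)prop-1-ynyloxy]hex-5-enyl 3-methylbutanoate (C4 epimers), via diol 27 (not isolated)
Conditions: Bu4NF/AcOH (1:1), THF, 0 °C → rt
Reagents that add atoms: none
Why: Buffered fluoride removes both secondary triethylsilyl ethers while the triisopropylsilyl ether persists, and the freed C6 hydroxyl should close onto the acrylate ester (5-exo-trig lactonisation) to the 6,12-olide, whose trans fusion was fixed in step 14.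

**Step 17**
Reactants: 28 the lactone alcohol of step 16
Product: 29 (1R,3S)-1-[(2R,3R)-2-ethenyl-4-methylidene-5-oxooxolan-3-yl]-3-methyl-4-oxo-3-[3-(triisopropylsilyloxy)prop-1-ynyloxy]hex-5-enyl 3-methylbutanoate
Conditions: Dess–Martin periodinane, pyridine, CH2Cl2, 0 °C
Reagents that add atoms: none
Why: Dess–Martin oxidation of the allylic alcohol gives the vinyl ketone and merges the C1 epimers; it precedes metathesis so that no allylic-alcohol vinyl group remains from which a five-membered enyne closure onto the alkynyl ether could start.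

**Step 18**
Reactants: 29 the vinyl ketone of step 17
Product: 30 cis-cyclooct-2-enone (6R,7R,8R,10S): eight-membered ring C1(=O)–C2=C5–C6–C7–C8–C9–C10, trans-fused 6,12-olide with 11(13)-methylidene, 8-(3-methylbutanoate), C10 bearing methyl and the 3-(triisopropylsilyloxy)prop-1-ynyl ether
Conditions: second-generation Hoveyda–Grubbs catalyst [RuCl2(H2IMes)(=CH-C6H4-2-O-i-Pr)] (10 mol %), CH2Cl2 (1 mM), 40 °C
Reagents that add atoms: none
Why: In this ring-closing metathesis the catalyst should load on the C6 vinyl group (the vinyl ketone is a poor initiation site) and close onto the enone, the ring size enforcing the cis alkene; the internal alkynyl ether is flanked by a quaternary carbon and a silyloxymethyl group, and 40 °C stays below the retro-ene cleavage of the tertiary alkynyl ether.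

**Step 19**
Reactants: 30 the cyclooctenone alkynyl ether of step 18
Product: 32 (2Z,4Z,6R,7R,8R,10S)-1-oxo-15-(triisopropylsilyloxy)-3,10-epoxygermacra-2,4,11(13)-trien-12,6-olide 8-(3-methylbutanoate), via cyclobutene 31 (not isolated)
Conditions: hν (350–366 nm, Pyrex), degassed CH2Cl2, −40 °C; then dark, → 25 °C
Reagents that add atoms: none
Why: Proposed new method: excitation of the enone gives the triplet, whose α-carbon C2 adds to the oxygen-bearing alkyne carbon C3 in a 5-exo-dig (1,5) closure that forms the furanone ring through C1, C10 and the ether oxygen, the resulting 1,4-biradical (vinyl radical at C4, ring radical at C5) closes to cyclobutene 31, and on warming 31 opens by thermal conrotatory 4π ring opening across C2–C5, which expands the eight-membered ring to the ten-membered carbocycle. The closest known reaction type is the intramolecular enone–alkyne [2+2] photocycloaddition followed by cyclobutene opening as a two-carbon ring expansion; new here are the alkynyl ether as 2π partner and its attachment through the α'-oxygen of a cyclooctenone. Compound 31 should open near room temperature because its double bond sits at the fusion with the five-membered ring and the breaking C2–C5 bond is flanked by the ketone on one side and the enol ether on the other (push–pull). No stereocentre is created in the product; in 31, C2 is fixed by the tether on the face of the C10–O bond and C5 by cis closure of the four-membered ring. The step needs straight regiochemistry, secured by the two-atom tether and by the match of the nucleophilic alkyne carbon C4 with the enone β-carbon C5, and a cis-fused cyclobutene, secured because both radical centres can relax before the second bond forms while C4 is held on the face of the C2–C3 bond; conrotation must then turn C1 outward (C1 and the ether oxygen share the five-membered ring) and C6 inward, giving the cis C4=C5 alkene. Irradiating cold keeps 31 closed until the lamp is off, so the strongly absorbing dienone product is not exposed to light, and at these wavelengths the α-methylene lactone does not absorb.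

**Step 20**
Reactants: 32 the C15 triisopropylsilyl ether of step 19
Product: 33 (2Z,4Z,6R,7R,8R,10S)-15-hydroxy-1-oxo-3,10-epoxygermacra-2,4,11(13)-trien-12,6-olide 8-(3-methylbutanoate) (CNP0171896.1)
Conditions: HF·pyridine, pyridine, THF, 0 °C → rt
Reagents that add atoms: none
Why: Buffered hydrogen fluoride cleaves the primary allylic silyl ether under conditions that leave the α-methylene lactone, the isovalerate and the furanone dienone alone, and no stereocentre is affected.

**Compound list**
1 | (S)-citramalic acid | OC(=O)[C@@](C)(O)CC(=O)O | starting material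
2 | 2-[(4S)-2,2,4-trimethyl-5-oxo-1,3-dioxolan-4-yl]acetic acid | CC1(C)OC(=O)[C@](C)(CC(=O)O)O1 | intermediate
3 | (5S)-5-(2-hydroxyethyl)-2,2,5-trimethyl-1,3-dioxolan-4-one | CC1(C)OC(=O)[C@](C)(CCO)O1 | intermediate (not isolated)
4 | (3S)-3-hydroxy-3-methyloxolan-2-one | C[C@]1(O)CCOC1=O | intermediate
5 | trichloroethylene | ClC=C(Cl)Cl | starting material
6 | (3S)-3-[(E)-1,2-dichloroethenyloxy]-3-methyloxolan-2-one | C[C@]1(O/C(Cl)=C\Cl)CCOC1=O | intermediate
7 | (3S)-3-[(E)-1,2-dichloroethenyloxy]-3-methyloxolan-2-ol (anomer mixture) | C[C@]1(O/C(Cl)=C\Cl)CCOC1O | intermediate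
8 | vinylmagnesium bromide | C=C[Mg]Br | starting material
9 | (3S)-3-[(E)-1,2-dichloroethenyloxy]-3-methylhex-5-ene-1,4-diol (C4 epimers) | C=CC(O)[C@](C)(CCO)O/C(Cl)=C\Cl | intermediate
10 | (3S)-3-[(E)-1,2-dichloroethenyloxy]-3-methyl-1,4-bis(triethylsilyloxy)hex-5-ene (C4 epimers) | C=CC(O[Si](CC)(CC)CC)[C@](C)(CCO[Si](CC)(CC)CC)O/C(Cl)=C\Cl | intermediate
11 | lithium alkynyl ether from 10 | C=CC(O[Si](CC)(CC)CC)[C@](C)(CCO[Si](CC)(CC)CC)OC#C[Li] | intermediate (not isolated)
12 | lithium 3-alkoxyprop-2-yn-1-olate from 11 | C=CC(O[Si](CC)(CC)CC)[C@](C)(CCO[Si](CC)(CC)CC)OC#CCO[Li] | intermediate (not isolated)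
13 | (3S)-3-methyl-1,4-bis(triethylsilyloxy)-3-[3-(triisopropylsilyloxy)prop-1-ynyloxy]hex-5-ene (C4 epimers) | C=CC(O[Si](CC)(CC)CC)[C@](C)(CCO[Si](CC)(CC)CC)OC#CCO[Si](C(C)C)(C(C)C)C(C)C | intermediate
14 | (3S)-3-methyl-4-(triethylsilyloxy)-3-[3-(triisopropylsilyloxy)prop-1-ynyloxy]hex-5-en-1-ol (C4 epimers) | C=CC(O[Si](CC)(CC)CC)[C@](C)(CCO)OC#CCO[Si](C(C)C)(C(C)C)C(C)C | intermediate
15 | (3S)-3-methyl-4-(triethylsilyloxy)-3-[3-(triisopropylsilyloxy)prop-1-ynyloxy]hex-5-enal (C4 epimers) | C=CC(O[Si](CC)(CC)CC)[C@](C)(CC=O)OC#CCO[Si](C(C)C)(C(C)C)C(C)C | intermediate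
16 | (R)-but-3-ene-1,2-diol | OC[C@H](O)C=C | starting material
17 | (R)-1,2-bis(triethylsilyloxy)but-3-ene | C=C[C@@H](O[Si](CC)(CC)CC)CO[Si](CC)(CC)CC | intermediate
18 | (R)-2-(triethylsilyloxy)but-3-enal | C=C[C@@H](O[Si](CC)(CC)CC)C=O | intermediate
19 | methyl propiolate | C#CC(=O)OC | starting material
20 | [1-(methoxycarbonyl)ethenyl]diisobutylaluminium | COC(=O)C(=C)[Al](CC(C)C)CC(C)C | intermediate (not isolated)
21 | methyl (4R)-3-hydroxy-2-methylidene-4-(triethylsilyloxy)hex-5-enoate (C3 epimers) | C=C[C@@H](O[Si](CC)(CC)CC)C(O)C(=C)C(=O)OC | intermediate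
22 | methyl (2Z,4R)-2-(bromomethyl)-4-(triethylsilyloxy)hexa-2,5-dienoate | C=C[C@@H](O[Si](CC)(CC)CC)/C=C(\CBr)C(=O)OC | intermediate
23 | allylindium dibromide from 22 | C=C[C@@H](O[Si](CC)(CC)CC)/C=C(\C[In](Br)Br)C(=O)OC | intermediate (not isolated)
24 | methyl (3R,4R,6S)-4-hydroxy-6-methyl-2-methylidene-7-(triethylsilyloxy)-3-[(1R)-1-(triethylsilyloxy)prop-2-enyl]-6-[3-(triisopropylsilyloxy)prop-1-ynyloxy]non-8-enoate (C7 epimers) | C=C(C(=O)OC)[C@@H]([C@H](O[Si](CC)(CC)CC)C=C)[C@H](O)C[C@](C)(OC#CCO[Si](C(C)C)(C(C)C)C(C)C)C(O[Si](CC)(CC)CC)C=C | intermediate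
25 | isovaleric anhydride | CC(C)CC(=O)OC(=O)CC(C)C | starting material
26 | 4-(3-methylbutanoate) of 24 (C7 epimers) | C=C(C(=O)OC)[C@@H]([C@H](O[Si](CC)(CC)CC)C=C)[C@H](OC(=O)CC(C)C)C[C@](C)(OC#CCO[Si](C(C)C)(C(C)C)C(C)C)C(O[Si](CC)(CC)CC)C=C | intermediate
27 | diol from 26 (both triethylsilyl groups removed; spatial arrangement at C6, C7, C8, C10 as in 26; C1 epimers) | C=C(C(=O)OC)[C@@H]([C@H](O)C=C)[C@H](OC(=O)CC(C)C)C[C@](C)(OC#CCO[Si](C(C)C)(C(C)C)C(C)C)C(O)C=C | intermediate (not isolated)
28 | (1R,3S)-1-[(2R,3R)-2-ethenyl-4-methylidene-5-oxooxolan-3-yl]-4-hydroxy-3-methyl-3-[3-(triisopropylsilyloxy)prop-1-ynyloxy]hex-5-enyl 3-methylbutanoate (C4 epimers) | C=C1C(=O)O[C@H](C=C)[C@H]1[C@H](OC(=O)CC(C)C)C[C@](C)(OC#CCO[Si](C(C)C)(C(C)C)C(C)C)C(O)C=C | intermediate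
29 | (1R,3S)-1-[(2R,3R)-2-ethenyl-4-methylidene-5-oxooxolan-3-yl]-3-methyl-4-oxo-3-[3-(triisopropylsilyloxy)prop-1-ynyloxy]hex-5-enyl 3-methylbutanoate | C=C1C(=O)O[C@H](C=C)[C@H]1[C@H](OC(=O)CC(C)C)C[C@](C)(OC#CCO[Si](C(C)C)(C(C)C)C(C)C)C(=O)C=C | intermediate
30 | cis-cyclooct-2-enone (6R,7R,8R,10S) with trans-fused 11(13)-methylidene-6,12-olide, 8-(3-methylbutanoate) and C10 methyl/3-(triisopropylsilyloxy)prop-1-ynyl ether | C=C1C(=O)O[C@@H]2/C=C\C(=O)[C@](C)(C[C@@H](OC(=O)CC(C)C)[C@@H]12)OC#CCO[Si](C(C)C)(C(C)C)C(C)C | intermediate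
31 | cis-fused cyclobutene photoadduct (C2–C3 and C4–C5 bonds formed on the face of the C10–O bond, C3=C4 double bond) | C=C1C(=O)O[C@@H]2[C@H]3C(CO[Si](C(C)C)(C(C)C)C(C)C)=C4O[C@@](C)(C[C@@H](OC(=O)CC(C)C)[C@@H]12)C(=O)[C@@H]34 | intermediate (not isolated)
32 | (2Z,4Z,6R,7R,8R,10S)-1-oxo-15-(triisopropylsilyloxy)-3,10-epoxygermacra-2,4,11(13)-trien-12,6-olide 8-(3-methylbutanoate) | C=C1C(=O)O[C@@H]2/C=C(/CO[Si](C(C)C)(C(C)C)C(C)C)C3=CC(=O)[C@](C)(C[C@@H](OC(=O)CC(C)C)[C@@H]12)O3 | intermediate
33 | (2Z,4Z,6R,7R,8R,10S)-15-hydroxy-1-oxo-3,10-epoxygermacra-2,4,11(13)-trien-12,6-olide 8-(3-methylbutanoate), CNP0171896.1 | C=C1C(=O)O[C@@H]2/C=C(/CO)C3=CC(=O)[C@](C)(C[C@@H](OC(=O)CC(C)C)[C@@H]12)O3 | target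

**Step count:** 20 steps in total; longest linear sequence 16 steps (steps 1–9 and 14–20).

**Steps most likely to fail**

Step 19. The excited cyclooctenone may decay by cis–trans isomerisation or hydrogen abstraction instead of adding to the alkyne, or the biradical may close to a trans-fused cyclobutene, whose opening would give the trans C4=C5 isomer. The fallback sets out from alcohol 28 and uses a dienyne ring-closing metathesis cascade, a known reaction type. Second-generation Grubbs catalyst [RuCl2(H2IMes)(PCy3)(=CHPh)] in dilute CH2Cl2 at 40 °C loads on the allylic-alcohol vinyl group. Ring-closing enyne metathesis onto the alkynyl ether then forms the five-membered ring with the C2=C3 bond, and the vinyl carbene at C4 closes the ten-membered ring onto the C6 vinyl group. This gives the macrocyclic dihydrofuranol F1. Dess–Martin oxidation of its C1 carbinol gives the furanone and rejoins the route at 32. In this variant the C4=C5 geometry is set by ring strain and not by orbital symmetry.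

Step 18. The ruthenium alkylidene may engage the alkynyl ether (enyne metathesis), or the tertiary alkynyl ether may fragment thermally before the slow eight-membered closure. The fallback sets out from 29, whose alkyne is masked with Co2(CO)8 (CH2Cl2, rt) as the hexacarbonyldicobalt complex F2. Such complexes are inert to metathesis catalysts and cannot undergo the retro-ene reaction. Ring-closing metathesis under the conditions of step 18 then gives the complexed cyclooctenone F3. Decomplexation with NMO (CH2Cl2, 0 °C) rejoins the route at 30.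

Step 14. The aldehyde may approach the allylindium unit on the face syn to the silyloxy group, which gives the wrong C6/C7 relationship, and the β-alkynyloxy aldehyde may lose the ynolate. The fallback sets out from 21 and fixes the C6/C7 relationship by a ring. Aqueous HCl in THF removes the silyl group and closes the lactone to the hydroxy lactone F4. PBr3 (Et2O, 0 °C) converts F4 with allylic transposition into the 3-(bromomethyl)butenolide F5. Indium-mediated coupling of F5 with 15 delivers C8 to C7 on the ring face opposite the C6 vinyl group and gives the trans lactone directly. The ring-locked E allyl unit is expected to give the 7,8-anti alcohol F6. Mitsunobu esterification of F6 with isovaleric acid (PPh3, DIAD, THF, 0 °C) inverts C8 and gives the ester F7. Buffered Bu4NF removes its C1 silyl ether and rejoins the route at 28.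

**Further compounds**
F1 | step 19 | (2Z,4Z,6R,7R,8R,10S)-1-hydroxy-15-(triisopropylsilyloxy)-3,10-epoxygermacra-2,4,11(13)-trien-12,6-olide 8-(3-methylbutanoate) (C1 epimers) | C=C1C(=O)O[C@@H]2/C=C(/CO[Si](C(C)C)(C(C)C)C(C)C)C3=CC(O)[C@](C)(C[C@@H](OC(=O)CC(C)C)[C@@H]12)O3
F2 | step 18 | hexacarbonyldicobalt complex of the alkyne of 29 | C=C1C(=O)O[C@H](C=C)[C@H]1[C@H](OC(=O)CC(C)C)C[C@](C)(OC23C4(CO[Si](C(C)C)(C(C)C)C(C)C)[Co]2(=C=O)(=C=O)(=C=O)[Co]34(=C=O)(=C=O)=C=O)C(=O)C=C
F3 | step 18 | hexacarbonyldicobalt complex of the alkyne of 30 | C=C1C(=O)O[C@@H]2/C=C\C(=O)[C@](C)(C[C@@H](OC(=O)CC(C)C)[C@@H]12)OC34C5(CO[Si](C(C)C)(C(C)C)C(C)C)[Co]3(=C=O)(=C=O)(=C=O)[Co]45(=C=O)(=C=O)=C=O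
F4 | step 14 | (5R)-5-ethenyl-4-hydroxy-3-methylideneoxolan-2-one (C4 epimers) | C=C[C@H]1OC(=O)C(=C)C1O
F5 | step 14 | (5R)-3-(bromomethyl)-5-ethenylfuran-2(5H)-one | C=C[C@H]1OC(=O)C(CBr)=C1
F6 | step 14 | C8 epimer of the lactone alcohol: trans lactone with free C8 hydroxyl and C1 triethylsilyl ether (C1 epimers) | C=C1C(=O)O[C@H](C=C)[C@H]1[C@@H](O)C[C@](C)(OC#CCO[Si](C(C)C)(C(C)C)C(C)C)C(O[Si](CC)(CC)CC)C=C
F7 | step 14 | C1 triethylsilyl ether of 28 (C1 epimers) | C=C1C(=O)O[C@H](C=C)[C@H]1[C@H](OC(=O)CC(C)C)C[C@](C)(OC#CCO[Si](C(C)C)(C(C)C)C(C)C)C(O[Si](CC)(CC)CC)C=C
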